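Epsilon carries 1.33 times the scavenger of theta, yet at 15.0 min the two runs have lost 14.1% and 14.2% of their electrophile, a gap of 0.1 percentage points against a reading scatter of 0.3 points.

| flask | electrophile | nucleophile | free base | scavenger | remark | time |
|---|---|---|---|---|---|---|
| theta | 0.50 M | 0.65 M | 0.40 M | 0.90 M | run made earlier |  |
| epsilon | 0.50 M | 0.65 M | 0.40 M | 1.2 M | run made earlier |  |
| midnight | 0.50 M | 0.650 M | 0.400 M | 0.600 M |  | 80 min |
| summer | 0.50 M | 0.650 M | 0.800 M | 0.600 M |  | 80 min |

| run | time / min | electrophile / % | target / % |
|---|---|---|---|
| theta | 2.50 | 97.5 | 3.1 |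
| theta | 5.00 | 95.2 | 5.9 |
| theta | 8.00 | 91.8 | 8.1 |
| theta | 10.0 | 90.3 | 10.0 |
| theta | 12.0 | 87.9 | 11.8 |
| theta | 15.0 | 85.9 | 14.3 |
| epsilon | 2.50 | 96.9 | 2.7 |
| epsilon | 5.00 | 95.4 | 5.8 |
| epsilon | 8.00 | 91.4 | 7.9 |
| epsilon | 10.0 | 89.8 | 10.0 |
| epsilon | 12.0 | 88.4 | 12.1 |
| epsilon | 15.0 | 85.8 | 13.5 |

(each reading ± 0.3 percentage points)

- the earlier runs were read with a standard deviation of 0.3 percentage points
- a reading or a percentage of target counts all its forms, free or not
- no earlier run changes the charge of free base; that part of a forecast is a guess

- part of the electrophile that has reacted at the end, midnight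
- part of the electrophile that has reacted at the end, summer
- what raising the concentration of free base from its lowest to its highest value here does to the part of the electrophile that has reacted (changes below 5 percentage points count as none) (it rises / it falls / no change)

So the readings show no order in scavenger between these two charges. Midnight and summer, at 0.600 M, lie below that span, and carrying the result down to them is an assumption.

Which concentration then sets the order? In the theta run, target stands at 14.3% at the last reading, matching the electrophile lost, so the readings can be treated as one step. Electrophile is the limiting reagent, but c(nucleophile) is charged at just 1.30 times c(electrophile). Theta and epsilon share one charge of nucleophile and so do not test its order; I take the rate as first order in each of the pair, with c(nucleophile) falling along with c(electrophile), not as pseudo-first-order.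

How fast is that step? The mean target of theta and epsilon at that time, 13.9%, gives 0.0163 L mol⁻¹ min⁻¹. This is the pair constant: the second-order constant implied by a conversion X at time t if c(nucleophile) falls one for one with c(electrophile), k = ln[(c(nucleophile) − X c(electrophile)) / ((1 − X) c(nucleophile))] / ((c(nucleophile) − c(electrophile)) t), with charged concentrations.

Held constant over 80 min, it gives my own reckoning of 48.3% for midnight. No earlier run changes free base, so for summer I carry the same figure as a guess.

The forecast gives 50% (45% to 57%) for midnight, above my figure, and 62% (47% to 72%) for summer, with the verdict it rises: “I guess partial catalysis, about 62%, so it probably rises, but this is uncertain.”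

The flask gives 45.6% for midnight and 47.0% for summer, a change of 1.4 points, so the answer is no change.

    electrophile + nucleophile → acid set free + target (k = 2.90 × 10⁻⁴ L mol⁻¹ s⁻¹)
    nucleophile + acid set free ⇌ protonated nucleophile, settled at all times (K = 630 L mol⁻¹)
    acid set free + free base ⇌ salt of the base, settled at all times (K = 4.00 L mol⁻¹)
    acid set free + free base ⇌ idle adduct, settled at all times (K = 660 L mol⁻¹)
    acid set free + scavenger → scavenged by-product (k = 0.00550 L mol⁻¹ s⁻¹)
    crystals ⇌ target, rate k6*(cs6 - [target]) while solid is left; crystals form when [target] > cs6 (solubility = 0.340 M, k = 0.0400 s⁻¹)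
    acid set free + target → side product (k = 2.50 × 10⁻⁵ L mol⁻¹ s⁻¹)

Read back through the same formula, midnight's 45.6% gives a pair constant of 0.0147 L mol⁻¹ min⁻¹, lower than the 0.0163 L mol⁻¹ min⁻¹ read from theta and epsilon, and the same flask read at 2.5 h, at 60.3%, gives 0.0133 L mol⁻¹ min⁻¹. In midnight the half-life of electrophile by its step with nucleophile, 61 min at the charged amounts, has grown to 130 min at 80.0 min, when protonated nucleophile stands at 0.112 M there against 0.0769 M in summer.

All runs are simulated for an exercise; scatter was added.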